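Grey, the flask asked about, reads flat from its first reading with starting material still in it, so ask what stopped it.

the same everywhere: starting material 0.80 M; free catalyst 0.80 mM

| run | partner | temperature | remark | time |
|---|---|---|---|---|
| grey | 1.2 M | 20 °C | the very flask that is asked about, followed so far |  |
| violet | 0.60 M | 15 °C | run made earlier |  |
| flask | 1.20 M | 20 °C |  | 20 h |

- grey (time / h: product / %, starting material / %): 2.00: 78, 22; 5.00: 78, 24; 10.0: 78, 25; 15.0: 77, 23; 20.0: 79, 25
- violet (time / min: product / %, starting material / %): 15.0: 22, 80; 30.0: 30, 69; 50.0: 39, 60; 60.0: 43, 58; 80.0: 47, 55

(standard deviation of a reading: 1.5 percentage points)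

- Friday's: at 20 h take out 90% of the by-product then present, then wait 20 h
- Thursday's: at 20 h add free catalyst, 100% of the amount charged, then wait 20 h
- Monday's: change nothing and wait 20 h more
- Sunday's: at 20 h add partner, 50.0% of the amount charged, then wait 20 h
- Tuesday's: at 20 h raise the temperature by 10 K, then wait 20 h

- additions bring no volume worth counting

* product, in percent of the starting material first charged, at 20 h
* what to do for the largest gain in product; "none" if nothing gains more than 2 percentage points (Friday's / Thursday's / Monday's / Sunday's / Tuesday's / none)
* product present, in percent of the starting material first charged, after Monday's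
* product present, in percent of the starting material first charged, after Sunday's

Compare two amounts in grey. Read [product] as 0.624 M and set it against the [partner] charged, 1.20 M. Divide the first by the second and call the result the partner yield, product won per partner charged: 52.0%, a reading with the scatter of its readings. No time enters this ratio.

Violet, with half the partner and at 15 °C, gives 62.7% by its last reading, with product still rising there. The two runs differ in temperature as well as in partner, and violet is not flat, so this comparison is rough, but it leads me to tie product to partner. My reading is that partner is the limiting reagent in grey, even at 1.50 equivalents, and that 0.576 M of it went elsewhere.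

So I expect grey to stay near 78%. Sunday's adds 0.600 M of partner, and at this yield that is worth 0.312 M of product, more than the 0.176 M of starting material still unconverted. I therefore expect Sunday's to convert nearly all of that starting material, and I expect nothing from the options that add no partner.

The forecast gives 78% now (76.5% to 79.5%), 78% after Monday's, 86% after Sunday's (82% to 89%), and chooses Friday's, on the ground that “Equilibrium is therefore the simple reading”. We agree on the first two and part on the last two.

The flask gives 77.1% at 20 h, 77.1% after Monday's and 100% after Sunday's. The best choice is Sunday's, a gain of 23 percentage points, while Friday's gains 0 points.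

    catalyst intermediate A ⇌ by-product + catalyst intermediate B (K = 0.330 M, k = 118 min⁻¹, Ea = 63.0 kJ mol⁻¹, ΔH = −4.00 kJ mol⁻¹)
    catalyst intermediate C → free catalyst + product (k = 89.9 min⁻¹, Ea = 67.0 kJ mol⁻¹)
    partner → decomposed reagent (k = 0.0268 min⁻¹, Ea = 86.0 kJ mol⁻¹)
    starting material + catalyst intermediate B ⇌ catalyst intermediate C (K = 42.0 M⁻¹, k = 820 M⁻¹ min⁻¹, Ea = 45.0 kJ mol⁻¹, ΔH = −44.0 kJ mol⁻¹)
    partner + free catalyst → catalyst intermediate A (k = 67.8 M⁻¹ min⁻¹, Ea = 51.0 kJ mol⁻¹)
    (constants at 20 °C)

At 20.0 h the flask holds 0% of its partner, with decomposed reagent at 0.583 M and by-product at 0.617 M; its 77.1% is a partner yield of 51.4%. Now take the neighbour with [starting material] at 2.0 M, the partner unchanged. Grey's partner yield gives it 31.2% product. That flask ends at 31.8% product, with 68.2% of its starting material and 0% of its partner left.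

(All runs are calculated from invented constants; the scatter is artificial.)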